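## Retrosynthetic overview

1. Target 16 ⇐ alcohol 15 (O-methylation) ⇐ C4-epimeric alcohol 13 (Mitsunobu inversion) ⇐ silyl ether 12; these closing steps only correct the oxygen at C4.
2. Key disconnection in 12: the bond between the quaternary ring carbon C6 and the side-chain carbon Cα. It is the central bond of a 1,4-diketone, ArC(=O)–Cα–C6–C1(=O), so each end is a ketone α-carbon. Both enol oxygens can therefore be tied to one SiMe2 group and the bond closed oxidatively inside a seven-membered O–Si–O ring.
3. 12 ⇐ silyl bis-enol ether 11 ⇐ allyl enone 6 + aryl ethyl ketone 7; 6 ⇐ enone 4 (α′-allylation) ⇐ 4-silyloxycyclohexanone 1 (enantioselective deprotonation, Saegusa oxidation).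
4. Ring order: no ring is built. The cyclohexenone ring is that of 1 and the arene that of 7; the only ring formed is the transient siloxane ring of the key step.
5. Stereocontrol: the C4 silyloxy group (S, from step 1) steers the coupling to the opposite face and sets C6; the tether and the Z-enol ether set Cα; C4 is then inverted.

Key step: step 5

Remark on locants: ring carbons are numbered as in cyclohex-2-en-1-one (C1 = ring C=O, C4 = oxygen-bearing carbon, C6 = quaternary carbon); Cα is the CH(CH3) carbon of the side chain.

Assumption: the lithium amide from (R,R)-bis(1-phenylethyl)amine is taken to give the (S)-enol ether 3, as with other 4-substituted cyclohexanones; if the sense were opposite, the (S,S)-amine would be used.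

## Route

Step 1
Reactants: 1 4-[(tert-butyldimethylsilyl)oxy]cyclohexan-1-one
Product: 3 (S)-trimethylsilyl enol ether of 1, via lithium (S)-enolate of the silyloxy ketone 2 (not isolated)
Conditions: (R,R)-bis(1-phenylethyl)amine, n-BuLi, LiCl, TMSCl (in situ quench), THF, −100 → −78 °C
Reagents that add atoms: chlorotrimethylsilane, C[Si](C)(C)Cl
Why: Enantioselective deprotonation of a 4-substituted cyclohexanone (chiral lithium amide desymmetrisation) with internal silyl quench; the chiral base removes one of the two enantiotopic axial α-protons and so fixes the only stereocentre of the ring fragment (silyloxy carbon, S).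

Step 2
Reactants: 3 (S)-trimethylsilyl enol ether
Product: 4 (4S)-4-[(tert-butyldimethylsilyl)oxy]cyclohex-2-en-1-one
Conditions: Pd(OAc)2 (10 mol %), O2 (1 atm), DMSO, rt
Reagents that add atoms: none
Why: Saegusa–Ito oxidation (Pd(II) enolate, β-hydride elimination, Pd reoxidised by O2) places the double bond where the enol ether was, so the stereocentre is untouched and becomes C4 of the enone.

Step 3
Reactants: 4 (4S)-4-[(tert-butyldimethylsilyl)oxy]cyclohex-2-en-1-one
Product: 6 (4S,6S)-4-[(tert-butyldimethylsilyl)oxy]-6-(prop-2-en-1-yl)cyclohex-2-en-1-one (trans isomer expected as the major one; the 6R epimer is carried along), via lithium cross-conjugated dienolate 5 (not isolated)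
Conditions: LDA, THF, −78 °C; then allyl bromide, DMPU, −78 → −40 °C
Reagents that add atoms: allyl bromide, C=CCBr
Why: Kinetic α′-deprotonation gives the cross-conjugated dienolate, which is C-allylated (enolate alkylation) mainly anti to the silyloxy group; the C6 configuration does not matter because C6 is enolised again in step 4.

Step 4
Reactants: 7 1-(3,4-dimethoxyphenyl)propan-1-one; 6 (4S,6S)-4-[(tert-butyldimethylsilyl)oxy]-6-(prop-2-en-1-yl)cyclohex-2-en-1-one
Product: 11 mixed dimethylsilyl bis-enol ether of 6 (C1–O/C6 enol) plus 7 ((Z)-enol), via lithium (Z)-enolate of the aryl ketone 8 (not isolated), via chlorodimethylsilyl (Z)-enol ether 9 (not isolated), via lithium dienolate of the allyl enone 10 (not isolated)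
Conditions: 7, LDA, THF, −78 °C; Me2SiCl2 (5 equiv), −78 °C → rt, volatiles removed in vacuo; then lithium dienolate from 6 (LDA, THF, −78 °C), −78 → 0 °C; used without chromatography
Reagents that add atoms: dichlorodimethylsilane, C[Si](C)(Cl)Cl
Why: Two successive O-silylations of lithium enolates at one silicon (silyl enol ether formation); LDA gives the Z-enolate of the aryl ethyl ketone, excess Me2SiCl2 prevents double displacement in the first stage, and the kinetic tetrasubstituted dienolate of 6 is trapped on oxygen in the second.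

Step 5
Reactants: 11 mixed dimethylsilyl bis-enol ether
Product: 12 (4S,6R)-4-[(tert-butyldimethylsilyl)oxy]-6-[(2S)-1-(3,4-dimethoxyphenyl)-1-oxopropan-2-yl]-6-(prop-2-en-1-yl)cyclohex-2-en-1-one
Conditions: CAN (2.2 equiv), NaHCO3 (4.4 equiv), MeCN/EtCN 6:1, −10 °C
Reagents that add atoms: none
Why: Ce(IV) removes one electron from the more electron-rich aryl enol ether of 11; the radical cation is attacked at Cα by the nucleophilic ring carbon C6 of the tethered 2-silyloxydiene, and a second one-electron oxidation followed by loss of the Me2Si bridge gives both ketones with the ring double bond left at C2=C3. The closest known reaction type is the CAN-mediated oxidative coupling of unsymmetrical dialkylsilyl bis-enol ethers to 1,4-diketones (silicon-tethered oxidative enolate heterocoupling), which is known for aryl ketone/cyclic ketone pairs and for fully substituted α-carbons. No ring of the target is closed: the only ring is the transient seven-membered 1,3-dioxa-2-silacycle of the transition state (bond formation endo to the tether), which forces heterocoupling and is cleaved in the same operation. C6 should be set by attack anti to the C4 silyloxy group (axial attack on the half-chair with pseudo-equatorial OTBS, the syn approach being 1,3-diaxial to it); Cα should be set by the tether, which holds the two C–O bonds syn so that the methyl group of the Z-enol ether (cis to oxygen) lies anti to the allyl group and the hydrogen sits between allyl and C5, giving 6R,2′S. The step needs heterocoupling over homocoupling (secured by the tether), bond formation at C6 rather than at oxygen or C2 (C6 is the nucleophilic terminus of the dienol ether), and oxidation of the enol ethers in preference to the allyl group, the veratryl ring and the TBS ether (the enol ethers are the most easily oxidised π-systems, and NaHCO3 buffers the acid formed).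

Step 6
Reactants: 12 coupled silyl ether
Product: 13 (4S,6R)-6-[(2S)-1-(3,4-dimethoxyphenyl)-1-oxopropan-2-yl]-4-hydroxy-6-(prop-2-en-1-yl)cyclohex-2-en-1-one
Conditions: HF·pyridine, pyridine, THF, 0 °C → rt
Reagents that add atoms: none
Why: Fluoride-mediated Si–O cleavage (silyl ether deprotection) under buffered conditions that leave the enone, both ketones and the epimerisable Cα untouched.

Step 7
Reactants: 13 (4S)-alcohol
Product: 14 (1R,5R)-5-[(2S)-1-(3,4-dimethoxyphenyl)-1-oxopropan-2-yl]-4-oxo-5-(prop-2-en-1-yl)cyclohex-2-en-1-yl 4-nitrobenzoate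
Conditions: 4-nitrobenzoic acid, PPh3, DIAD, THF, 0 °C → rt
Reagents that add atoms: 4-nitrobenzoic acid, O=C(O)c1ccc(cc1)[N+](=O)[O-]
Why: Mitsunobu reaction: the alkoxyphosphonium ion of the secondary allylic alcohol is displaced by 4-nitrobenzoate with SN2 inversion, so the oxygen ends cis to the ketone side chain and trans to allyl (ring C4 now R); the 4-nitrobenzoate also offers a chance of enantiomeric enrichment by recrystallisation.

Step 8
Reactants: 14 4-nitrobenzoate
Product: 15 (4R,6R)-6-[(2S)-1-(3,4-dimethoxyphenyl)-1-oxopropan-2-yl]-4-hydroxy-6-(prop-2-en-1-yl)cyclohex-2-en-1-one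
Conditions: K2CO3 (0.2 equiv), MeOH, 0 °C
Reagents that add atoms: none
Why: Base-catalysed transesterification (methanolysis) of the activated aryl ester; C6 is quaternary, so no elimination of the γ-oxygen is possible, and the mild conditions should spare Cα.

Step 9
Reactants: 15 (4R)-alcohol
Product: 16 (4R,6R)-6-[(2S)-1-(3,4-dimethoxyphenyl)-1-oxopropan-2-yl]-4-methoxy-6-(prop-2-en-1-yl)cyclohex-2-en-1-one (target)
Conditions: MeI (excess), Ag2O, 4 Å MS, CH2Cl2, rt, dark
Reagents that add atoms: iodomethane, CI
Why: Purdie methylation (Ag2O/MeI) etherifies the secondary allylic alcohol with retention under neutral conditions, avoiding enolate formation at either ketone.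

## Compound list

1 | 4-[(tert-butyldimethylsilyl)oxy]cyclohexan-1-one | O=C1CCC(O[Si](C)(C)C(C)(C)C)CC1 | starting material
2 | lithium (4S)-4-[(tert-butyldimethylsilyl)oxy]cyclohex-1-en-1-olate (formed in situ) | [Li]OC1=CC[C@@H](O[Si](C)(C)C(C)(C)C)CC1 | intermediate
3 | tert-butyl(dimethyl){[(1S)-4-[(trimethylsilyl)oxy]cyclohex-3-en-1-yl]oxy}silane | C[Si](C)(C)OC1=CC[C@@H](O[Si](C)(C)C(C)(C)C)CC1 | intermediate
4 | (4S)-4-[(tert-butyldimethylsilyl)oxy]cyclohex-2-en-1-one | O=C1CC[C@H](O[Si](C)(C)C(C)(C)C)C=C1 | intermediate
5 | lithium (4S)-4-[(tert-butyldimethylsilyl)oxy]cyclohexa-1,5-dien-1-olate (formed in situ) | [Li]OC1=CC[C@H](O[Si](C)(C)C(C)(C)C)C=C1 | intermediate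
6 | (4S,6S)-4-[(tert-butyldimethylsilyl)oxy]-6-(prop-2-en-1-yl)cyclohex-2-en-1-one | C=CC[C@H]1C[C@H](O[Si](C)(C)C(C)(C)C)C=CC1=O | intermediate
7 | 1-(3,4-dimethoxyphenyl)propan-1-one | CCC(=O)c1ccc(OC)c(OC)c1 | starting material
8 | lithium (1Z)-1-(3,4-dimethoxyphenyl)prop-1-en-1-olate (formed in situ) | C/C=C(\O[Li])c1ccc(OC)c(OC)c1 | intermediate
9 | chloro{[(1Z)-1-(3,4-dimethoxyphenyl)prop-1-en-1-yl]oxy}dimethylsilane (formed in situ) | C/C=C(\O[Si](C)(C)Cl)c1ccc(OC)c(OC)c1 | intermediate
10 | lithium (4S)-4-[(tert-butyldimethylsilyl)oxy]-2-(prop-2-en-1-yl)cyclohexa-1,5-dien-1-olate (formed in situ) | [Li]OC1=C(CC=C)C[C@H](O[Si](C)(C)C(C)(C)C)C=C1 | intermediate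
11 | {[(4S)-4-[(tert-butyldimethylsilyl)oxy]-2-(prop-2-en-1-yl)cyclohexa-1,5-dien-1-yl]oxy}{[(1Z)-1-(3,4-dimethoxyphenyl)prop-1-en-1-yl]oxy}dimethylsilane | C/C=C(\O[Si](C)(C)OC1=C(CC=C)C[C@H](O[Si](C)(C)C(C)(C)C)C=C1)c1ccc(OC)c(OC)c1 | intermediate
12 | (4S,6R)-4-[(tert-butyldimethylsilyl)oxy]-6-[(2S)-1-(3,4-dimethoxyphenyl)-1-oxopropan-2-yl]-6-(prop-2-en-1-yl)cyclohex-2-en-1-one | C=CC[C@]1([C@H](C)C(=O)c2ccc(OC)c(OC)c2)C[C@H](O[Si](C)(C)C(C)(C)C)C=CC1=O | intermediate
13 | (4S,6R)-6-[(2S)-1-(3,4-dimethoxyphenyl)-1-oxopropan-2-yl]-4-hydroxy-6-(prop-2-en-1-yl)cyclohex-2-en-1-one | C=CC[C@]1([C@H](C)C(=O)c2ccc(OC)c(OC)c2)C[C@H](O)C=CC1=O | intermediate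
14 | (1R,5R)-5-[(2S)-1-(3,4-dimethoxyphenyl)-1-oxopropan-2-yl]-4-oxo-5-(prop-2-en-1-yl)cyclohex-2-en-1-yl 4-nitrobenzoate | C=CC[C@]1([C@H](C)C(=O)c2ccc(OC)c(OC)c2)C[C@@H](OC(=O)c2ccc(cc2)[N+](=O)[O-])C=CC1=O | intermediate
15 | (4R,6R)-6-[(2S)-1-(3,4-dimethoxyphenyl)-1-oxopropan-2-yl]-4-hydroxy-6-(prop-2-en-1-yl)cyclohex-2-en-1-one | C=CC[C@]1([C@H](C)C(=O)c2ccc(OC)c(OC)c2)C[C@@H](O)C=CC1=O | intermediate
16 | (4R,6R)-6-[(2S)-1-(3,4-dimethoxyphenyl)-1-oxopropan-2-yl]-4-methoxy-6-(prop-2-en-1-yl)cyclohex-2-en-1-one | C=CC[C@]1([C@H](C)C(=O)c2ccc(OC)c(OC)c2)C[C@@H](OC)C=CC1=O | target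

## Step count and risks

Total step count: 9. Longest linear sequence: 9 steps (1 → 16); ketone 7 enters at step 4.

Steps most likely to fail:

1. Step 5 (key step). Possible failures are erosion of the simple diastereoselectivity at Cα or of the facial selectivity at C6, competing one-electron oxidation of the veratryl ring, and solvolysis of the Si–O bonds before coupling. The fallback sets out from 6 and 7 and comes back at 12. Ketone 6 is converted (LDA, TMSCl, THF, −78 °C) into its trimethylsilyl dienol ether F1, and 7 is brominated (CuBr2, EtOAc/CHCl3, reflux) to racemic 2-bromo-1-(3,4-dimethoxyphenyl)propan-1-one F2. A visible-light photoredox radical alkylation (Ru(bpy)3Cl2, blue LED, DMF, rt) then adds the α-keto radical from the bromo ketone to C6 of the dienol ether, anti to the silyloxy group. This should give 12 together with its Cα epimer, which would be separated and recycled by base equilibration (DBU).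

2. Step 4. Possible failures are scrambling at silicon to the two symmetrical bis-enol ethers, incomplete O-silylation of the hindered tetrasubstituted dienolate, and hydrolysis of the chlorosilane on handling. The fallback sets out from 6 and 7 and comes back at 12 without a tether. The lithium dienolate of 6 and an excess of the lithium (Z)-enolate of 7 (both with LDA, THF, −78 °C) are oxidised together with Cu(II) 2-ethylhexanoate or Fe(acac)3 (−78 °C → rt) in an intermolecular oxidative enolate heterocoupling; control at Cα is lost and the epimers are separated. This fallback makes no new isolable compound (entry F0).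

3. Step 7. Possible failures are SN2′ attack or elimination of the activated allylic alcohol, and partial retention through an allylic cation. The fallback sets out from 13 and comes back at 15, so that step 8 is skipped. Alcohol 13 is oxidised with MnO2 (CH2Cl2, rt) to the ene-dione (5R)-5-[(2S)-1-(3,4-dimethoxyphenyl)-1-oxopropan-2-yl]-5-(prop-2-en-1-yl)cyclohex-2-ene-1,4-dione F3. Its less hindered enone carbonyl (flanked by CH2) is then reduced under reagent control by a Corey–Bakshi–Shibata reduction ((S)-Me-CBS, catecholborane, toluene, −40 °C; catalyst antipode chosen for hydride delivery that gives the 4R alcohol).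

## Further compounds

F0 | step 4 | none | none
F1 | step 5 | tert-butyl(dimethyl){[(1S)-5-(prop-2-en-1-yl)-4-[(trimethylsilyl)oxy]cyclohexa-2,4-dien-1-yl]oxy}silane (trimethylsilyl dienol ether of 6) | C[Si](C)(C)OC1=C(CC=C)C[C@H](O[Si](C)(C)C(C)(C)C)C=C1
F2 | step 5 | 2-bromo-1-(3,4-dimethoxyphenyl)propan-1-one (racemic) | CC(Br)C(=O)c1ccc(OC)c(OC)c1
F3 | step 7 | (5R)-5-[(2S)-1-(3,4-dimethoxyphenyl)-1-oxopropan-2-yl]-5-(prop-2-en-1-yl)cyclohex-2-ene-1,4-dione | C=CC[C@]1([C@H](C)C(=O)c2ccc(OC)c(OC)c2)CC(=O)C=CC1=O
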